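**Retrosynthetic overview**
1. The target is cut at the ester C–O bond into malonic acid and the free allylic alcohol, (5R,9R,10R)-labda-8(17),13E-dien-15-ol.
2. The E-trisubstituted alkene and C-15 come from a terminal alkyne by methylalumination and hydroxymethylation; the C-8 methylidene comes from a C-8 ketone by Wittig reaction.
3. Ring B is formed last, in the key step: a semipinacol ring expansion of a trans-hydrindane diol monomesylate, in which quaternary C-10 shifts from C-8 to C-9. The diol comes from Wittig union of a hydrindanone with a C5 alkynyl ylide, then dihydroxylation.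
4. Ring A is formed second: a hydrogen-atom-transfer-initiated 6-endo radical closure of a trans-2-allyl-3-isopropenyl-2-methylcyclopentanone builds the gem-dimethyl carbon.
5. The first ring is bought as 2-methylcyclopent-2-enone; an asymmetric Cu-catalysed isopropenyl 1,4-addition with enolate allylation sets C-5 and C-10, and C-9 is set by equilibration after the ring expansion.

Assumption: labdane numbering (C-5, C-9, C-10 …) is used in the explanations, and the alkynyl SiMe3 group of 7 is a protecting group that is removed in step 6.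

**Step 1**
Reactants: 1 2-methylcyclopent-2-en-1-one; 2 isopropenylmagnesium bromide; 3 allyl bromide
Product: 5 (2R,3R)-2-methyl-2-(prop-2-en-1-yl)-3-(prop-1-en-2-yl)cyclopentan-1-one, via magnesium enolate 4 (not isolated)
Conditions: 2 (1.3 equiv), Cu(OTf)2 (3 mol%), chiral hydroxyalkyl-imidazolinium NHC precursor (4 mol%, enantiomer giving 3R), Et2O, −30 °C; then 3 (3 equiv), DMPU, −30 °C → rt
Reagents that add atoms: none
Why: Proposed new method: a ligand-bound isopropenyl cuprate adds 1,4 to the α-methyl enone on the enantioface chosen by the chiral NHC and so sets C-3 (labdane C-5), and the regiodefined magnesium enolate 4 is then allylated anti to the new isopropenyl group, which sets the quaternary C-2 (labdane C-10) trans to it, the new element being an alkenyl Grignard reagent on a five-membered α-methyl enone; closest known reaction type: Cu/NHC-catalysed asymmetric conjugate addition of alkyl Grignard reagents to 2-methylcycloalkenones with enolate alkylation.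

**Step 2**
Reactants: 5 (2R,3R)-2-methyl-2-(prop-2-en-1-yl)-3-(prop-1-en-2-yl)cyclopentan-1-one
Product: 6 (3aR,7aR)-4,4,7a-trimethyloctahydro-1H-inden-1-one
Conditions: Mn(dpm)3 (10 mol%), PhSiH3 (slow addition), t-BuOOH, i-PrOH (0.01 M), rt
Reagents that add atoms: none
Why: Proposed new method: Mn–H transfers a hydrogen atom to the 1,1-disubstituted isopropenyl group (faster than to the monosubstituted allyl group) to give a tertiary radical that cannot close 5-exo, because that would give a trans-fused bicyclo[3.3.0]octanone, and therefore attacks the allyl terminus 6-endo, forming ring A and the gem-dimethyl quaternary carbon before the secondary radical is reduced by a second hydrogen-atom transfer, with no new stereocentre since the trans ring fusion was fixed in step 1; closest known reaction type: metal-hydride hydrogen-atom-transfer (Mukaiyama-type) reductive radical cyclisation and Giese addition of alkenes.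

**Step 3**
Reactants: 7 (5-chloropent-1-yn-1-yl)trimethylsilane
Product: 9 triphenyl[5-(trimethylsilyl)pent-4-yn-1-yl]phosphonium iodide, via iodide 8 (not isolated)
Conditions: PPh3, NaI, MeCN, reflux
Reagents that add atoms: triphenylphosphine (c1ccc(cc1)P(c1ccccc1)c1ccccc1); sodium iodide ([Na+].[I-])
Why: Finkelstein exchange gives the primary iodide, which quaternises PPh3 by SN2 (phosphonium salt formation); no stereocentre is involved.

**Step 4**
Reactants: 6 (3aR,7aR)-4,4,7a-trimethyloctahydro-1H-inden-1-one; 9 triphenyl[5-(trimethylsilyl)pent-4-yn-1-yl]phosphonium iodide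
Product: 11 trimethyl{(5Z)-5-[(3aR,7aR)-4,4,7a-trimethyloctahydro-1H-inden-1-ylidene]pent-1-yn-1-yl}silane, via phosphonium ylide 10 (not isolated)
Conditions: 9 (2.5 equiv), KHMDS (2.4 equiv), toluene, 0 °C → rt; then 6, 100 °C
Reagents that add atoms: none
Why: Wittig olefination with a non-stabilised ylide, which on α-quaternary cyclopentanones of the 17-oxo-steroid type places the alkyl chain syn to the quaternary carbon (Z), while the silyl cap keeps the alkyne inert to the base.

**Step 5**
Reactants: 11 trimethyl{(5Z)-5-[(3aR,7aR)-4,4,7a-trimethyloctahydro-1H-inden-1-ylidene]pent-1-yn-1-yl}silane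
Product: 12 (1S,3aR,7aR)-1-[(1R)-1-hydroxy-5-(trimethylsilyl)pent-4-yn-1-yl]-4,4,7a-trimethyloctahydro-1H-inden-1-ol
Conditions: OsO4 (5 mol%), NMO, acetone/H2O, rt
Reagents that add atoms: osmium tetroxide as catalytic oxygen carrier (O=[Os](=O)(=O)=O); N-methylmorpholine N-oxide (C[N+]1([O-])CCOCC1); water (O)
Why: Upjohn syn-dihydroxylation of the only alkene (the silyl alkyne is inert) from the face anti to the angular methyl group, which together with the Z geometry sets the (1S) tertiary and (1R) secondary carbinol centres.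

**Step 6**
Reactants: 12 (1S,3aR,7aR)-1-[(1R)-1-hydroxy-5-(trimethylsilyl)pent-4-yn-1-yl]-4,4,7a-trimethyloctahydro-1H-inden-1-ol
Product: 15 (1S,4aR,8aR)-1-(but-3-yn-1-yl)-5,5,8a-trimethyloctahydronaphthalen-2(1H)-one, via mesylate 13 (not isolated), via axial-chain silyl ketone 14 (not isolated)
Conditions: MsCl, Et3N, CH2Cl2, −10 °C; crude 13, Et3Al, CH2Cl2, −78 → 0 °C; then NaOMe (cat.), MeOH, rt
Reagents that add atoms: none
Why: Semipinacol ring expansion (Tsuchihashi–Suzuki type, as in steroid D-homoannulation): in the Al-chelated rotamer that keeps H in the crowded sector, the C1–C7a ring bond is antiperiplanar to C–OMs, so the quaternary carbon shifts with inversion at the carbinol carbon to give 14, and methoxide then equilibrates the α-centre to the equatorial (1S) epimer (labdane C-9) and removes the SiMe3 group.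

**Step 7**
Reactants: 15 (1S,4aR,8aR)-1-(but-3-yn-1-yl)-5,5,8a-trimethyloctahydronaphthalen-2(1H)-one
Product: 16 (1R,4aR,8aR)-1-(but-3-yn-1-yl)-5,5,8a-trimethyl-2-methylidenedecahydronaphthalene
Conditions: Ph3PCH3Br, NaHMDS, THF, 0 → 65 °C
Reagents that add atoms: methyltriphenylphosphonium bromide (C[P+](c1ccccc1)(c1ccccc1)c1ccccc1.[Br-])
Why: Wittig methylenation of the hindered ketone; the α-stereocentre is already the thermodynamic equatorial one, so the basic ylide cannot erode it (the descriptor changes to 1R only through the priority change).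

**Step 8**
Reactants: 16 (1R,4aR,8aR)-1-(but-3-yn-1-yl)-5,5,8a-trimethyl-2-methylidenedecahydronaphthalene
Product: 19 (2E)-3-methyl-5-[(1R,4aR,8aR)-5,5,8a-trimethyl-2-methylidenedecahydronaphthalen-1-yl]pent-2-en-1-ol, via alkenylalane 17 (not isolated), via lithium alanate 18 (not isolated)
Conditions: Me3Al, Cp2ZrCl2 (20 mol%), CH2Cl2, rt; then n-BuLi, THF, −78 °C; (CH2O)n, −78 °C → rt; aq. NH4Cl
Reagents that add atoms: trimethylaluminium (C[Al](C)C); formaldehyde as paraformaldehyde (C=O)
Why: Negishi Zr-catalysed carboalumination adds Me–Al syn across the terminal alkyne with Al at the terminus, which fixes the E geometry, and the ate complex is hydroxymethylated with retention, while the 1,1-disubstituted exocyclic alkene does not react.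

**Step 9**
Reactants: 19 (2E)-3-methyl-5-[(1R,4aR,8aR)-5,5,8a-trimethyl-2-methylidenedecahydronaphthalen-1-yl]pent-2-en-1-ol; 20 malonic acid
Product: 22 3-{[(2E)-3-methyl-5-[(1R,4aR,8aR)-5,5,8a-trimethyl-2-methylidenedecahydronaphthalen-1-yl]pent-2-en-1-yl]oxy}-3-oxopropanoic acid, via O-acylisourea 21 (not isolated)
Conditions: 20 (3 equiv), DCC (1.1 equiv), MeCN/THF, 0 °C → rt
Reagents that add atoms: none
Why: Carbodiimide-mediated mono-esterification (Steglich type), in which the excess diacid gives the half ester and the cold, neutral conditions leave the allylic ester, both alkenes and all stereocentres untouched.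

**Compound list**
1 | 2-methylcyclopent-2-en-1-one | CC1=CCCC1=O | starting material
2 | isopropenylmagnesium bromide (prop-1-en-2-ylmagnesium bromide) | C=C(C)[Mg]Br | starting material
3 | allyl bromide (3-bromoprop-1-ene) | C=CCBr | starting material
4 | bromomagnesium (3R)-2-methyl-3-(prop-1-en-2-yl)cyclopent-1-en-1-olate | CC1=C(O[Mg]Br)CC[C@@H]1C(C)=C | intermediate
5 | (2R,3R)-2-methyl-2-(prop-2-en-1-yl)-3-(prop-1-en-2-yl)cyclopentan-1-one | O=C1CC[C@H](C(C)=C)[C@@]1(C)CC=C | intermediate
6 | (3aR,7aR)-4,4,7a-trimethyloctahydro-1H-inden-1-one | O=C1CC[C@@H]2C(C)(C)CCC[C@]21C | intermediate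
7 | (5-chloropent-1-yn-1-yl)trimethylsilane | C[Si](C)(C)C#CCCCCl | starting material
8 | (5-iodopent-1-yn-1-yl)trimethylsilane | C[Si](C)(C)C#CCCCI | intermediate
9 | triphenyl[5-(trimethylsilyl)pent-4-yn-1-yl]phosphonium iodide | C[Si](C)(C)C#CCCC[P+](c1ccccc1)(c1ccccc1)c1ccccc1.[I-] | intermediate
10 | triphenyl[5-(trimethylsilyl)pent-4-yn-1-ylidene]-λ5-phosphane | C[Si](C)(C)C#CCCC=P(c1ccccc1)(c1ccccc1)c1ccccc1 | intermediate
11 | trimethyl{(5Z)-5-[(3aR,7aR)-4,4,7a-trimethyloctahydro-1H-inden-1-ylidene]pent-1-yn-1-yl}silane | C[Si](C)(C)C#CCC/C=C1/CC[C@@H]2C(C)(C)CCC[C@]21C | intermediate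
12 | (1S,3aR,7aR)-1-[(1R)-1-hydroxy-5-(trimethylsilyl)pent-4-yn-1-yl]-4,4,7a-trimethyloctahydro-1H-inden-1-ol | C[Si](C)(C)C#CCC[C@@H](O)[C@]1(O)CC[C@@H]2C(C)(C)CCC[C@]21C | intermediate
13 | (1R)-1-[(1S,3aR,7aR)-1-hydroxy-4,4,7a-trimethyloctahydro-1H-inden-1-yl]-5-(trimethylsilyl)pent-4-yn-1-yl methanesulfonate | C[Si](C)(C)C#CCC[C@@H](OS(C)(=O)=O)[C@]1(O)CC[C@@H]2C(C)(C)CCC[C@]21C | intermediate
14 | (1R,4aR,8aR)-5,5,8a-trimethyl-1-[4-(trimethylsilyl)but-3-yn-1-yl]octahydronaphthalen-2(1H)-one | O=C1CC[C@@H]2C(C)(C)CCC[C@@]2(C)[C@H]1CCC#C[Si](C)(C)C | intermediate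
15 | (1S,4aR,8aR)-1-(but-3-yn-1-yl)-5,5,8a-trimethyloctahydronaphthalen-2(1H)-one | O=C1CC[C@@H]2C(C)(C)CCC[C@@]2(C)[C@@H]1CCC#C | intermediate
16 | (1R,4aR,8aR)-1-(but-3-yn-1-yl)-5,5,8a-trimethyl-2-methylidenedecahydronaphthalene | C=C1CC[C@@H]2C(C)(C)CCC[C@@]2(C)[C@@H]1CCC#C | intermediate
17 | dimethyl{(1E)-2-methyl-4-[(1R,4aR,8aR)-5,5,8a-trimethyl-2-methylidenedecahydronaphthalen-1-yl]but-1-en-1-yl}alumane | C=C1CC[C@@H]2C(C)(C)CCC[C@@]2(C)[C@@H]1CC/C(C)=C/[Al](C)C | intermediate
18 | lithium butyl(dimethyl){(1E)-2-methyl-4-[(1R,4aR,8aR)-5,5,8a-trimethyl-2-methylidenedecahydronaphthalen-1-yl]but-1-en-1-yl}aluminate | C=C1CC[C@@H]2C(C)(C)CCC[C@@]2(C)[C@@H]1CC/C(C)=C/[Al-](C)(C)CCCC.[Li+] | intermediate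
19 | (2E)-3-methyl-5-[(1R,4aR,8aR)-5,5,8a-trimethyl-2-methylidenedecahydronaphthalen-1-yl]pent-2-en-1-ol | C=C1CC[C@@H]2C(C)(C)CCC[C@@]2(C)[C@@H]1CC/C(C)=C/CO | intermediate
20 | malonic acid (propanedioic acid) | OC(=O)CC(=O)O | starting material
21 | 3-{[(cyclohexylamino)(cyclohexylimino)methyl]oxy}-3-oxopropanoic acid | OC(=O)CC(=O)OC(=NC1CCCCC1)NC1CCCCC1 | intermediate
22 | 3-{[(2E)-3-methyl-5-[(1R,4aR,8aR)-5,5,8a-trimethyl-2-methylidenedecahydronaphthalen-1-yl]pent-2-en-1-yl]oxy}-3-oxopropanoic acid | C=C1CC[C@@H]2C(C)(C)CCC[C@@]2(C)[C@@H]1CC/C(C)=C/COC(=O)CC(=O)O | target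

**Step count**
Total: 9 steps. Longest linear sequence: 8 steps (steps 1, 2, 4, 5, 6, 7, 8, 9); step 3 is a one-step side branch.

**The three steps most likely to fail**

Step 2 (proposed new method). The risk is plain reduction of the isopropenyl group, or loss of a hydrogen atom from the cyclised radical to give ring alkenes. The fallback uses known chemistry, sets out from 5 and comes back at 6. Markovnikov addition of HBr (CH2Cl2, −78 °C) to the isopropenyl group gives the tertiary bromide (2R,3S)-3-(2-bromopropan-2-yl)-2-methyl-2-(prop-2-en-1-yl)cyclopentan-1-one F3. A conventional halogen-abstraction radical chain ((Me3Si)3SiH, AIBN, syringe pump, toluene, 90 °C) then closes ring A 6-endo, for the same strain reason, to give 6.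

Step 1 (proposed new method). The risk is low enantioselectivity or competing 1,2-addition with the alkenyl Grignard reagent. The fallback uses known chemistry, sets out from 1 (with 2 and 3) and comes back at 5. The ligand-free CuBr·SMe2-catalysed conjugate addition and allylation gives the racemic trans ketone rac-(2R*,3R*)-2-methyl-2-(prop-2-en-1-yl)-3-(prop-1-en-2-yl)cyclopentan-1-one F1. This is resolved classically: ketalisation with (2R,3R)-butane-2,3-diol (PPTS, benzene, Dean–Stark), chromatographic separation of the two diastereomeric dioxolanes, and hydrolysis (PPTS, acetone/H2O) of (2R,3R,6R,7R)-2,3,6-trimethyl-6-(prop-2-en-1-yl)-7-(prop-1-en-2-yl)-1,4-dioxaspiro[4.4]nonane F2 to give 5.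

Step 6 (the ring expansion). The risk is migration of the CH2 ring carbon instead of the quaternary one (which also follows if step 4 gives E-alkene), or epoxide formation. The fallback sets out from 12 and comes back at 15. Swern oxidation of the secondary alcohol gives the α-hydroxy ketone 1-[(1S,3aR,7aR)-1-hydroxy-4,4,7a-trimethyloctahydro-1H-inden-1-yl]-5-(trimethylsilyl)pent-4-yn-1-one F4. BF3·OEt2 (CH2Cl2, 0 °C) then promotes the chelation-controlled α-ketol rearrangement, in which the quaternary ring carbon migrates to the ketone carbon, to give the ring-expanded ketol (1R,4aR,8aR)-1-hydroxy-5,5,8a-trimethyl-1-[4-(trimethylsilyl)but-3-yn-1-yl]octahydronaphthalen-2(1H)-one F5. SmI2 (THF/MeOH) cleaves the α-hydroxyl to give 14 and its epimer, and NaOMe/MeOH desilylates and equilibrates these to 15.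

**Further compounds**
F1 | step 1 | rac-(2R*,3R*)-2-methyl-2-(prop-2-en-1-yl)-3-(prop-1-en-2-yl)cyclopentan-1-one (racemate, one enantiomer drawn) | O=C1CC[C@H](C(C)=C)[C@@]1(C)CC=C
F2 | step 1 | (2R,3R,6R,7R)-2,3,6-trimethyl-6-(prop-2-en-1-yl)-7-(prop-1-en-2-yl)-1,4-dioxaspiro[4.4]nonane | C12(CC[C@H](C(C)=C)[C@@]1(C)CC=C)O[C@H](C)[C@@H](C)O2
F3 | step 2 | (2R,3S)-3-(2-bromopropan-2-yl)-2-methyl-2-(prop-2-en-1-yl)cyclopentan-1-one | O=C1CC[C@H](C(C)(C)Br)[C@@]1(C)CC=C
F4 | step 6 | 1-[(1S,3aR,7aR)-1-hydroxy-4,4,7a-trimethyloctahydro-1H-inden-1-yl]-5-(trimethylsilyl)pent-4-yn-1-one | C[Si](C)(C)C#CCCC(=O)[C@]1(O)CC[C@@H]2C(C)(C)CCC[C@]21C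
F5 | step 6 | (1R,4aR,8aR)-1-hydroxy-5,5,8a-trimethyl-1-[4-(trimethylsilyl)but-3-yn-1-yl]octahydronaphthalen-2(1H)-one | O=C1CC[C@@H]2C(C)(C)CCC[C@@]2(C)[C@]1(O)CCC#C[Si](C)(C)C
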